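Readings and results stem from a simulated flask on assumed constants; scatter was added.

If D and Z came out even, cD over cZ would be one and its logarithm zero. I measure every flask from that even split. Here the enzyme J turns the substrate G into D, Z is the other product, and X is a further species in the flask.

| flask | G | J | X | temperature | remark | time |
|---|---|---|---|---|---|---|
| Saturday's | 0.010 M | 0.01 mol% | 2.8 µM | 0 °C | run made earlier |  |
| eta | 0.010 M | 0.01 mol% | 5.6 µM | 0 °C |  | 10 h |
| alpha | 0.010 M | 0.01 mol% | 5.6 µM |  | at 30 °C until 8.0 h, from then on at 0 °C | 10 h |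
| zeta | 0.010 M | 0.01 mol% | 5.6 µM | 30 °C |  | 10 h |

Saturday's run (percent of the G charged)

| time / h | D / % | Z / % |
|---|---|---|
| 0.250 | 4 | 1 |
| 0.417 | 5 | 0 |
| 0.833 | 10 | 0 |
| 1.50 | 19 | 0 |
| 3.00 | 35 | 2 |

(standard deviation of a reading: 1.5 percentage points)

- the earlier runs do not show what temperature does; that part of a forecast is a guess
- no earlier run changes the charge of X; that part of a forecast is a guess

1. the flask with the highest share of D in all that became D or Z ("all alike" if they lie within 1.5 percentage points) (eta / alpha / zeta / all alike)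
2. share of D in all that became D or Z, eta
3. share of D in all that became D or Z, alpha
4. share of D in all that became D or Z, zeta

Saturday's last reading, D 35% against Z 2% at 3.00 h, gives 2.86 for the logarithm of cD over cZ, which I call the lead of D. It is a rough reading, since Z carries a scatter of 1.5 percentage points. The share asked for is one over one plus the exponential of minus the lead. If D and Z pass into each other, a lead that stands level over a time long against the relaxation of that exchange is an equilibrium value (thermodynamic control). A lead still moving is set by rates (kinetic control).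

My own reckoning keeps Saturday's lead for eta, which has the same temperature. That gives a share of 94.6%. Doubling X is a guess, and so is any lead for the warm flasks, so I commit to no number there.

The forecast names eta, with 95% for eta, 82% for alpha and 80% for zeta, a lead of 1.39. Of alpha it says: “The final cold period barely matters, so it should be close to zeta.”

The flasks give eta as the highest, with 99.7% for eta, 90.6% for alpha and 90.2% for zeta.

    J → L (k = 0.00183 h⁻¹, Ea = 233 kJ mol⁻¹)
    G + J ⇌ Q (K = 42.0 M⁻¹, k = 7.47 × 10⁶ M⁻¹ h⁻¹, Ea = 41.0 kJ mol⁻¹, ΔH = −33.0 kJ mol⁻¹)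
    Q ⇌ J + D (K = 0.471 M, k = 28200 h⁻¹, Ea = 57.0 kJ mol⁻¹, ΔH = −33.0 kJ mol⁻¹)
    D ⇌ Z (K = 0.110, k = 0.0590 h⁻¹, Ea = 108 kJ mol⁻¹, ΔH = 8.00 kJ mol⁻¹)
    J + X ⇌ E (K = 1.67 × 10⁵ M⁻¹, k = 50300 M⁻¹ h⁻¹, Ea = 42.0 kJ mol⁻¹, ΔH = 23.0 kJ mol⁻¹)
    (constants at 30 °C)

Zeta's lead is 2.22 at 10 h and 2.21 at 100 h, so it stands level. The relaxation half-life of D and Z in zeta, 1.16 h, is short against 10 h. The way back from Z to D matters here: without it zeta's share is 60.5% instead of 90.2%. Eta is under kinetic control: its lead falls from 5.81 at 10 h to 3.28 at 100 h.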